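# Proposed synthesis of (E)-3-[(2S,3R)-2-(4-hydroxy-3,5-dimethoxyphenyl)-3-(hydroxymethyl)-7-methoxy-2,3-dihydrobenzofuran-5-yl]prop-2-enoic acid (CNP0224723.1)

## Analysis of the target

The target is a neolignan built on a 2,3-dihydrobenzofuran: benzene ring A is fused to dihydrofuran ring C. A 4-hydroxy-3,5-dimethoxyphenyl ring B sits on C2, a hydroxymethyl group on C3, a methoxy group on C7 and an (E)-propenoic acid on C5. C2 (S) and C3 (R) are the only stereocentres; they are adjacent and their substituents are trans across ring C. Trans is the more stable arrangement, so the relative configuration is the easier half of the problem and the absolute configuration the harder half. The sensitive parts are three. The free syringyl phenol is easily oxidised and can assist ionisation of the benzylic C2–O1 bond to a para-quinone methide under acid or hot base. The primary alcohol lies next to a benzylic centre. The acrylic acid is a Michael acceptor and is reducible. The synthesis is hard because two electron-rich arenes must be joined through two contiguous sp3 carbons with absolute control, and because the C3 arm and the side-chain carboxyl must end at different oxidation levels. The plan rests on the substitution of C3, which carries the ring-fusion carbon C3a, the oxygenated benzylic carbon C2 and one exocyclic oxygenated carbon. That is the array left when the carbonyl carbon of a 2-arylchroman-4-one is pushed out of the ring as an ester while its bond to the arene moves to C3, so rings A and C with both stereocentres map onto a flavanone with a single stereocentre.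

## Retrosynthetic reasoning

Target 16 is traced back to its methyl ester 15. Only the acyl C–O bond is cut. Carrying the acid as an ester keeps it out of the way of the palladium chemistry, and the last step is then a mild saponification that forms no carbon–carbon bond next to a free phenol and a free acid.

In 15 the bond between ring-A carbon C5 and the olefinic carbon is cut, giving aryl bromide 13 and methyl acrylate 14. C5 is para to O1, which is the position para to the phenol oxygen of acetophenone 1, where a halogen enters by simple electrophilic substitution. The bromine then rides unchanged through ring construction and rearrangement. Cutting the C=C bond instead would need an aryl aldehyde, which would not survive the hydride reduction of the C3 ester. The forward reaction must vinylate an electron-rich aryl bromide E-selectively in the presence of a free phenol and a primary alcohol.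

Alcohol 13 is traced back to ester 12 by functional-group interconversion: the hydroxymethyl group comes from a methyl ester and the phenol from its acetate, both released by one hydride reagent. Reducing the C3 carboxyl before the side-chain ester is introduced is what keeps the two carboxyl-level carbons distinguishable.

The key disconnection is made in 12. The C3–C3a bond is cut and C3a is reattached to the ester carbon, which returns the six-membered ketone 9. This trades two stereocentres for one and trades a dihydrofuran for a chromanone, a ring for which catalytic asymmetric access exists. It also means the ester carbon is in the molecule from the start and needs no separate introduction at C3. The forward reaction must oxidise C3, make the ring-A carbon migrate in preference to ring B or a hydrogen, and deliver the trans ester without touching C2.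

Flavanone 9 is cut at the C2–aryl bond into chromone 4 and boronic acid 8. This joins the two arenes convergently and lets a chiral catalyst set the only stereocentre that has to be made. Cutting O1–C2 instead (oxa-Michael closure of a chalcone) is a reversible reaction and gives the racemate. The forward reaction is a face-selective aryl transfer to C2 that must leave the C–Br bond and the aryl acetate alone.

Chromone 4 is cut at O1–C2 and C2–C3. C2 comes from a one-carbon unit at the formamide oxidation level condensed onto the methyl ketone of 2 through enaminone 3. The bromine of 2 comes from bromination of 1, where the hydroxyl has both ortho positions blocked and directs para.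

Boronic acid 8 is traced back through its pinacol ester 7 to aryl bromide 6 by exchange of C–B for C–Br, and 6 to phenol 5 by acetylation. The acetate is put on first because it must mask the phenol against the oxidant of the key step and lower the migratory aptitude of ring B there.

## Alternatives that were turned down

Alternative 1: Rings A and C would both be made in one gold-catalysed furan-yne benzannulation. The disconnection cuts C3a–C7a, C6–C7 and the C7–O bond, leading back to ynol ether A2, in which a 2,4-disubstituted furan is tied through C3 and C2 to an ethynyl ether oxygen. A cationic gold catalyst of the type Ph3PAuNTf2 would activate the alkyne, the furan would add, and the furan oxygen would end as the C7 phenol of A1. In its favour, the aromatic ring is built late from simple pieces and the substitution pattern of ring A follows from the furan. Against it for this target: A2 is a secondary benzylic alkynyl ether, a class that is awkward to prepare on a hindered carbinol and prone to sigmatropic rearrangement to ketenes on mild warming. Ynol ethers can also react with gold as ketene equivalents and not as plain alkynes. Both stereocentres of A2 would have to be set beforehand in an open chain. After A1 the route still needs methylation of the C7 phenol, differentiation of two primary silyl ethers so that only the C5 arm is oxidised, an olefination and the deprotections. The chosen strategy sets one stereocentre by catalysis, derives the second from it, and needs three steps after its key step; on the late construction of ring A, Alternative 1 is the more inventive.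

Alternative 2: Ring C would be closed by a Catellani annulation of aryl iodide A4 with the enantiopure cis epoxide A5, cutting C3–C3a and O1–C7a. Pd(OAc)2, a phosphine and norbornene would steer the ortho C–H carbon of A4 onto the non-benzylic epoxide carbon with inversion, and the released alkoxide would then close onto the ipso carbon to give A3. On convergence this alternative is stronger than the chosen route: two simple fragments give ring C with both bonds in one operation, and both stereocentres are carried in from the epoxide without any stereocentre being created in the step. Against it: the annulation is at its best with unhindered, terminal epoxides, whereas A5 is 2,3-disubstituted. The required attack at the non-benzylic carbon runs against the electronic bias of an electron-rich aryl epoxide, whose benzylic carbon is the more electrophilic. A Lewis-acidic palladium medium can isomerise such an epoxide to a carbonyl compound. A5 itself needs an asymmetric epoxidation of a cis alkene, and the C5 ester of A3 must still be taken through aldehyde and olefination stages and two deprotections. The chosen strategy offers instead a key step on exactly the substrate class for which it is known, and a bromide that becomes the side chain in one Heck reaction.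

Alternative 3: Ring C would be closed at O1–C2 from the open diol A7, a bisphenol whose carbinol epimers both ionise under Brønsted acid to the same ring-B para-quinone methide. The ring-A phenol then adds to C2 and gives the trans product A6, which is identical with compound 13 of the present route. The key step of this alternative is at least as reliable as the one chosen here, probably more so: it is a simple acid-promoted closure under thermodynamic control, it is stereoconvergent at C2, and it shares the same three-step endgame. What speaks against it is where the difficulty goes. The one fixed stereocentre of A7 bears ring A, the hydroxymethyl group and the carbinol. It would have to be made by an auxiliary-controlled aldol reaction of an ortho-oxygenated arylacetic acid that is not a stock material, and it stays alpha to a carbonyl, and so epimerisable, until that carbonyl is reduced. Two phenols need protection and release, and the step count from commercial materials is higher. The chosen strategy accepts a less predictable key step in exchange for a catalytic, auxiliary-free setting of absolute configuration and a shorter path.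

Key step: step 7

Assumption: the facial sense of the palladium-catalysed conjugate addition is taken from the behaviour of cyclic enones with this ligand class, so the (R)-configured pyridine-oxazoline is expected to give the (2S)-flavanone. If the sense proves opposite, the (S)-ligand is used with nothing else changed.

## Route

Step 1
Reactants: 1 1-(2-hydroxy-3-methoxyphenyl)ethanone
Product: 2 1-(5-bromo-2-hydroxy-3-methoxyphenyl)ethanone
Conditions: NBS, MeCN, 0 °C to rt
Reagents that add atoms: N-bromosuccinimide, O=C1CCC(=O)N1Br
Why: Electrophilic aromatic bromination; the hydroxyl is the strongest director and both of its ortho positions are occupied, so bromine should enter para to it, a site that is also meta to the acetyl group.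

Step 2
Reactants: 2 1-(5-bromo-2-hydroxy-3-methoxyphenyl)ethanone
Product: 4 6-bromo-8-methoxy-4H-chromen-4-one, via enaminone 3 (not isolated)
Conditions: Me2NCH(OMe)2, PhMe, 100 °C; then conc. HCl, CH2Cl2, 40 °C
Reagents that add atoms: N,N-dimethylformamide dimethyl acetal, COC(OC)N(C)C
Why: Condensation of the methyl ketone with the amide acetal gives the (E)-enaminone; under acid the phenol adds to its β-carbon and dimethylamine is expelled (addition–elimination), the standard enaminone route to chromones unsubstituted at C2 and C3.

Step 3
Reactants: 5 4-bromo-2,6-dimethoxyphenol
Product: 6 4-bromo-2,6-dimethoxyphenyl acetate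
Conditions: Ac2O, pyridine, DMAP (cat.), CH2Cl2, rt
Reagents that add atoms: acetic anhydride, CC(=O)OC(C)=O
Why: DMAP-catalysed O-acylation; the acetate masks the oxidation-prone phenol and makes ring B a poorer donor for steps 6 and 7.

Step 4
Reactants: 6 4-bromo-2,6-dimethoxyphenyl acetate
Product: 7 2,6-dimethoxy-4-(4,4,5,5-tetramethyl-1,3,2-dioxaborolan-2-yl)phenyl acetate
Conditions: B2pin2, PdCl2(dppf), KOAc, 1,4-dioxane, 90 °C
Reagents that add atoms: bis(pinacolato)diboron, CC1(C)OB(OC1(C)C)B1OC(C)(C)C(C)(C)O1
Why: Miyaura borylation (oxidative addition of zerovalent palladium into C–Br, acetate-assisted transmetalation from the diboron, reductive elimination); the anhydrous, weakly basic medium should leave the aryl acetate intact.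

Step 5
Reactants: 7 2,6-dimethoxy-4-(4,4,5,5-tetramethyl-1,3,2-dioxaborolan-2-yl)phenyl acetate
Product: 8 (4-acetoxy-3,5-dimethoxyphenyl)boronic acid
Conditions: NaIO4, THF/H2O, rt; then 1 M HCl, rt
Reagents that add atoms: water, O
Why: Hydrolysis of the pinacol boronate, driven by periodate cleavage of the released diol; dilute acid at room temperature is too mild to hydrolyse the hindered aryl acetate at a competing rate.

Step 6
Reactants: 4 6-bromo-8-methoxy-4H-chromen-4-one; 8 (4-acetoxy-3,5-dimethoxyphenyl)boronic acid
Product: 9 4-[(2S)-6-bromo-8-methoxy-4-oxochroman-2-yl]-2,6-dimethoxyphenyl acetate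
Conditions: Pd(OCOCF3)2 (10 mol %), (R)-4-tert-butyl-2-(pyridin-2-yl)-4,5-dihydrooxazole (12 mol %), NH4PF6 (30 mol %), H2O (5 equiv.), ClCH2CH2Cl, 60 °C
Reagents that add atoms: none
Why: Enantioselective conjugate addition of an arylboronic acid to a chromone under divalent palladium catalysis; transmetalation gives an arylpalladium species, insertion of the chromone C2=C3 bond places the aryl group on C2 from the face left open by the tert-butyl group of the ligand (this sets C2 as S), and water protonates the palladium enolate. No zerovalent palladium is formed in the cycle, so the aryl bromide should not react.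

Step 7
Reactants: 9 4-[(2S)-6-bromo-8-methoxy-4-oxochroman-2-yl]-2,6-dimethoxyphenyl acetate
Product: 12 methyl (2S,3S)-2-(4-acetoxy-3,5-dimethoxyphenyl)-5-bromo-7-methoxy-2,3-dihydrobenzofuran-3-carboxylate (2,3-trans), via methyl enol ether 10 (not isolated), via trans-iodanyl dimethyl ketal 11 (not isolated)
Conditions: PhI(OAc)2 (1.2 equiv.), conc. H2SO4, HC(OMe)3, 0 °C to rt; aq. NaHCO3 work-up
Reagents that add atoms: trimethyl orthoformate, COC(OC)OC; water, O
Why: Acid and the orthoformate turn ketone 9 into enol ether 10, whose C3 attacks the trivalent iodine centre on the face anti to the pseudo-equatorial C2 aryl group, and methanol released from the orthoformate then adds to C4 to give ketal 11 with the iodanyl group equatorial and trans to the aryl group. In 11 the ring bond C4–C4a is antiperiplanar to the C3–I bond, so the ring-A carbon shifts from C4 to C3 as iodobenzene leaves, forming C3–C3a with inversion at C3 and leaving a dimethoxycarbenium ion that ends as the methyl ester on work-up. The closest known reaction type is the oxidative 1,2-aryl-shift ring contraction of flavanones by trivalent iodine reagents or Tl(NO3)3 in acidified orthoformate. Ring C is closed not by cyclisation of a chain but by contraction of the six-membered pyranone, the migrating arene carbon bridging C4 and C3 in a phenonium-like three-centre transition state. The new stereocentre C3 is controlled by C2: anti iodination followed by invertive migration puts the ester trans to the aryl group, which is also the more stable arrangement, and C2 itself is not touched. The step needs the oxidant to choose the enol ether over the arenes, which the acetate on ring B and the bromine on ring A help by lowering ring electron density. It also needs ring-A migration to win over a shift of ring B from C2 (isoflavone pathway) and over loss of the C2 hydrogen (flavone pathway), which the weakly donating acetylated ring B, its equatorial position and the water-free ketalising medium should favour.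

Step 8
Reactants: 12 methyl (2S,3S)-2-(4-acetoxy-3,5-dimethoxyphenyl)-5-bromo-7-methoxy-2,3-dihydrobenzofuran-3-carboxylate
Product: 13 4-[(2S,3R)-5-bromo-3-(hydroxymethyl)-7-methoxy-2,3-dihydrobenzofuran-2-yl]-2,6-dimethoxyphenol
Conditions: LiBH4 (excess), THF/MeOH, 0 °C to rt; aq. NH4Cl
Reagents that add atoms: none
Why: Hydride reduction of the methyl ester to the primary alcohol, with the activated aryl acetate cleaved by the same reagent; the aryl bromide is inert and neither stereocentre is touched (the C3 descriptor changes from S to R only because the substituent priorities change).

Step 9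
Reactants: 13 4-[(2S,3R)-5-bromo-3-(hydroxymethyl)-7-methoxy-2,3-dihydrobenzofuran-2-yl]-2,6-dimethoxyphenol; 14 methyl acrylate
Product: 15 methyl (E)-3-[(2S,3R)-2-(4-hydroxy-3,5-dimethoxyphenyl)-3-(hydroxymethyl)-7-methoxy-2,3-dihydrobenzofuran-5-yl]prop-2-enoate
Conditions: Pd(OAc)2, P(o-tol)3, Et3N, DMF, 100 °C
Reagents that add atoms: none
Why: Mizoroki–Heck reaction; oxidative addition into C–Br, syn carbopalladation of the acrylate at its β-carbon and syn β-hydride elimination should give the (E)-cinnamate, and free hydroxyl groups are tolerated by this reaction.

Step 10
Reactants: 15 methyl (E)-3-[(2S,3R)-2-(4-hydroxy-3,5-dimethoxyphenyl)-3-(hydroxymethyl)-7-methoxy-2,3-dihydrobenzofuran-5-yl]prop-2-enoate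
Product: 16 (E)-3-[(2S,3R)-2-(4-hydroxy-3,5-dimethoxyphenyl)-3-(hydroxymethyl)-7-methoxy-2,3-dihydrobenzofuran-5-yl]prop-2-enoic acid
Conditions: LiOH, THF/MeOH/H2O, rt; then 1 M HCl to pH 3–4, 0 °C
Reagents that add atoms: lithium hydroxide, [Li+].[OH-]
Why: Saponification of the conjugated methyl ester by acyl–oxygen cleavage; room temperature and a cold, mild acidification avoid ionising the benzylic C2–O1 bond, which the free para-phenol of ring B could otherwise assist.

## Compound list

1 | 1-(2-hydroxy-3-methoxyphenyl)ethanone | CC(=O)c1cccc(OC)c1O | starting material
2 | 1-(5-bromo-2-hydroxy-3-methoxyphenyl)ethanone | CC(=O)c1cc(Br)cc(OC)c1O | intermediate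
3 | (E)-1-(5-bromo-2-hydroxy-3-methoxyphenyl)-3-(dimethylamino)prop-2-en-1-one (enaminone, formed in the flask, not isolated) | CN(C)/C=C/C(=O)c1cc(Br)cc(OC)c1O | intermediate
4 | 6-bromo-8-methoxy-4H-chromen-4-one | O=c1ccoc2c(OC)cc(Br)cc12 | intermediate
5 | 4-bromo-2,6-dimethoxyphenol | COc1cc(Br)cc(OC)c1O | starting material
6 | 4-bromo-2,6-dimethoxyphenyl acetate | COc1cc(Br)cc(OC)c1OC(C)=O | intermediate
7 | 2,6-dimethoxy-4-(4,4,5,5-tetramethyl-1,3,2-dioxaborolan-2-yl)phenyl acetate | COc1cc(B2OC(C)(C)C(C)(C)O2)cc(OC)c1OC(C)=O | intermediate
8 | (4-acetoxy-3,5-dimethoxyphenyl)boronic acid | COc1cc(B(O)O)cc(OC)c1OC(C)=O | intermediate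
9 | 4-[(2S)-6-bromo-8-methoxy-4-oxochroman-2-yl]-2,6-dimethoxyphenyl acetate, the (2S)-flavanone | COc1cc([C@H]2Oc3c(OC)cc(Br)cc3C(=O)C2)cc(OC)c1OC(C)=O | intermediate
10 | 4-[(2S)-6-bromo-4,8-dimethoxy-2H-chromen-2-yl]-2,6-dimethoxyphenyl acetate (methyl enol ether, formed in the flask, not isolated) | COc1cc([C@H]2Oc3c(OC)cc(Br)cc3C(OC)=C2)cc(OC)c1OC(C)=O | intermediate
11 | 4-[(2R,3R)-3-[acetoxy(phenyl)iodanyl]-6-bromo-4,4,8-trimethoxychroman-2-yl]-2,6-dimethoxyphenyl acetate (aryl and iodanyl groups trans; C2 geometry as in 9, its descriptor changes only formally; formed in the flask, not isolated) | COc1cc([C@H]2Oc3c(OC)cc(Br)cc3C(OC)(OC)[C@@H]2I(OC(C)=O)c4ccccc4)cc(OC)c1OC(C)=O | intermediate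
12 | methyl (2S,3S)-2-(4-acetoxy-3,5-dimethoxyphenyl)-5-bromo-7-methoxy-2,3-dihydrobenzofuran-3-carboxylate (2,3-trans) | COc1cc([C@H]2Oc3c(OC)cc(Br)cc3[C@@H]2C(=O)OC)cc(OC)c1OC(C)=O | intermediate
13 | 4-[(2S,3R)-5-bromo-3-(hydroxymethyl)-7-methoxy-2,3-dihydrobenzofuran-2-yl]-2,6-dimethoxyphenol (2,3-trans) | COc1cc([C@H]2Oc3c(OC)cc(Br)cc3[C@@H]2CO)cc(OC)c1O | intermediate
14 | methyl acrylate | C=CC(=O)OC | starting material
15 | methyl (E)-3-[(2S,3R)-2-(4-hydroxy-3,5-dimethoxyphenyl)-3-(hydroxymethyl)-7-methoxy-2,3-dihydrobenzofuran-5-yl]prop-2-enoate | COc1cc([C@H]2Oc3c(OC)cc(/C=C/C(=O)OC)cc3[C@@H]2CO)cc(OC)c1O | intermediate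
16 | (E)-3-[(2S,3R)-2-(4-hydroxy-3,5-dimethoxyphenyl)-3-(hydroxymethyl)-7-methoxy-2,3-dihydrobenzofuran-5-yl]prop-2-enoic acid | COc1cc([C@H]2Oc3c(OC)cc(/C=C/C(=O)O)cc3[C@@H]2CO)cc(OC)c1O | target

## Step count and least certain steps

Total step count: 10 steps. Longest linear sequence: 8 steps (5 to 6 to 7 to 8 to 9 to 12 to 13 to 15 to 16, that is steps 3 to 10). The branch from 1 (steps 1 and 2) joins at step 6.

Step 7 (key step). Three things are most likely to go wrong. The C3-iodanyl intermediate may lose the C2 hydrogen instead of rearranging, which leads to the flavone. Ring B may migrate from C2 in place of the ring-A carbon, which leads to the isoflavone skeleton. The acetate may be lost by acid-catalysed methanolysis, after which the liberated phenol would be oxidised. A slow acid-promoted opening of the pyranone would in addition erode the configuration at C2. The fallback keeps the same 1,2-shift of the ring-A carbon but reaches it through a carbene; it sets out from 9 and comes back at 12. Ketone 9 is deprotonated with LiN(SiMe3)2 (1.05 equiv., −78 °C, where the ketone is far more acidic than the acetate) and C-acylated with 2,2,2-trifluoroethyl trifluoroacetate to the 3-trifluoroacetyl flavanone F1. Without isolation, F1 is treated with methanesulfonyl azide and Et3N and gives the 3-diazo flavanone F2 by detrifluoroacetylative diazo transfer. Irradiation of F2 at 365 nm in methanol triggers a Wolff rearrangement, and the ring-contracted ketene is trapped as the methyl ester. This is expected as 12 together with its C3 epimer, the cis ester F3, which a catalytic amount of DBU in CH2Cl2 should equilibrate to the more stable trans ester 12.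

Step 6. Poor facial selectivity with this particular chromone, or slow transmetalation with competing protodeboronation of the electron-rich boronic acid, would give 9 in low enantiomeric purity or low conversion. The fallback builds the flavanone without palladium and resolves it; it sets out from 2 and comes back at 9. Acid-mediated Claisen–Schmidt condensation (BF3·OEt2, dioxane) of 2 with 4-hydroxy-3,5-dimethoxybenzaldehyde F4 gives the 2'-hydroxychalcone F5. NaOAc in refluxing ethanol closes F5 to the racemic 4'-hydroxyflavanone F6, and acetylation (Ac2O, pyridine) gives the racemic acetate F7. Kinetic resolution by asymmetric transfer hydrogenation with RuCl(p-cymene)[(R,R)-TsDPEN] and HCO2H/Et3N, stopped near half conversion, should reduce the (2R) ketone to the cis-flavan-4-ol F8 and leave 9, which is separated by chromatography.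

Step 9. Oxidative addition into the electron-rich C–Br bond may be slow. At the temperature then needed, the catalyst may decompose, or the amine base may promote reversible opening of ring C through the quinone methide of the free phenol. That opening would not touch C3 but would cost material. The fallback replaces carbopalladation by a cross-coupling that runs at lower temperature; it sets out from 13 and comes back at 15. Suzuki–Miyaura coupling of 13 with methyl (E)-3-(4,4,5,5-tetramethyl-1,3,2-dioxaborolan-2-yl)prop-2-enoate F9, using Pd(OAc)2 with 2-dicyclohexylphosphino-2',6'-dimethoxybiphenyl and K3PO4 in dioxane/water at 60–80 °C, should give 15 directly with the E geometry carried in by the boronate.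

Step 5. Partial hydrolysis of the aryl acetate, or protodeboronation of the electron-rich boronic acid in the acidic periodate medium, would lower the quality of 8; free boronic acids of this kind are also awkward to isolate because they dehydrate to boroxines. The fallback goes through a crystalline salt; it sets out from 7 and comes back at 8. KHF2 in aqueous methanol converts 7 into potassium (4-acetoxy-3,5-dimethoxyphenyl)trifluoroborate F10, which is collected by crystallisation, and Me3SiCl with water in acetonitrile then hydrolyses F10 to 8 under mild, non-oxidising conditions.

## Further compounds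

F1 | step 7 | 4-[(2S)-6-bromo-8-methoxy-4-oxo-3-(trifluoroacetyl)chroman-2-yl]-2,6-dimethoxyphenyl acetate (C3 epimers and enol form, not isolated) | COc1cc([C@H]2Oc3c(OC)cc(Br)cc3C(=O)C2C(=O)C(F)(F)F)cc(OC)c1OC(C)=O
F2 | step 7 | 4-[(2R)-6-bromo-3-diazo-8-methoxy-4-oxochroman-2-yl]-2,6-dimethoxyphenyl acetate (C2 geometry as in 9, descriptor changes only formally) | COc1cc([C@H]2Oc3c(OC)cc(Br)cc3C(=O)C2=[N+]=[N-])cc(OC)c1OC(C)=O
F3 | step 7 | methyl (2S,3R)-2-(4-acetoxy-3,5-dimethoxyphenyl)-5-bromo-7-methoxy-2,3-dihydrobenzofuran-3-carboxylate (2,3-cis) | COc1cc([C@H]2Oc3c(OC)cc(Br)cc3[C@H]2C(=O)OC)cc(OC)c1OC(C)=O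
F4 | step 6 | 4-hydroxy-3,5-dimethoxybenzaldehyde | COc1cc(C=O)cc(OC)c1O
F5 | step 6 | (E)-1-(5-bromo-2-hydroxy-3-methoxyphenyl)-3-(4-hydroxy-3,5-dimethoxyphenyl)prop-2-en-1-one | COc1cc(/C=C/C(=O)c2cc(Br)cc(OC)c2O)cc(OC)c1O
F6 | step 6 | racemic 6-bromo-2-(4-hydroxy-3,5-dimethoxyphenyl)-8-methoxychroman-4-one | COc1cc(C2Oc3c(OC)cc(Br)cc3C(=O)C2)cc(OC)c1O
F7 | step 6 | racemic 4-(6-bromo-8-methoxy-4-oxochroman-2-yl)-2,6-dimethoxyphenyl acetate | COc1cc(C2Oc3c(OC)cc(Br)cc3C(=O)C2)cc(OC)c1OC(C)=O
F8 | step 6 | 4-[(2R,4R)-6-bromo-4-hydroxy-8-methoxychroman-2-yl]-2,6-dimethoxyphenyl acetate (2,4-cis) | COc1cc([C@@H]2Oc3c(OC)cc(Br)cc3[C@H](O)C2)cc(OC)c1OC(C)=O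
F9 | step 9 | methyl (E)-3-(4,4,5,5-tetramethyl-1,3,2-dioxaborolan-2-yl)prop-2-enoate | COC(=O)/C=C/B1OC(C)(C)C(C)(C)O1
F10 | step 5 | potassium (4-acetoxy-3,5-dimethoxyphenyl)trifluoroborate | [K+].COc1cc([B-](F)(F)F)cc(OC)c1OC(C)=O
A1 | alternative 1 | (2S,3R)-3,5-bis(tert-butyldimethylsilyloxymethyl)-2-[3,5-dimethoxy-4-(triisopropylsilyloxy)phenyl]-2,3-dihydrobenzofuran-7-ol | COc1cc([C@H]2Oc3c(O)cc(CO[Si](C)(C)C(C)(C)C)cc3[C@@H]2CO[Si](C)(C)C(C)(C)C)cc(OC)c1O[Si](C(C)C)(C(C)C)C(C)C
A2 | alternative 1 | ethynyl (1S,2R)-3-(tert-butyldimethylsilyloxy)-2-[4-(tert-butyldimethylsilyloxymethyl)furan-2-yl]-1-[3,5-dimethoxy-4-(triisopropylsilyloxy)phenyl]propyl ether | COc1cc([C@H]([C@@H](CO[Si](C)(C)C(C)(C)C)c2cc(CO[Si](C)(C)C(C)(C)C)co2)OC#C)cc(OC)c1O[Si](C(C)C)(C(C)C)C(C)C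
A3 | alternative 2 | methyl (2S,3R)-3-(tert-butyldimethylsilyloxymethyl)-7-methoxy-2-[3,5-dimethoxy-4-(methoxymethoxy)phenyl]-2,3-dihydrobenzofuran-5-carboxylate | COCOc1c(OC)cc([C@H]2Oc3c(OC)cc(C(=O)OC)cc3[C@@H]2CO[Si](C)(C)C(C)(C)C)cc1OC
A4 | alternative 2 | methyl 4-iodo-3-methoxybenzoate | COC(=O)c1ccc(I)c(OC)c1
A5 | alternative 2 | tert-butyl{[(2S,3R)-3-[3,5-dimethoxy-4-(methoxymethoxy)phenyl]oxiran-2-yl]methoxy}dimethylsilane (cis epoxide) | COCOc1c(OC)cc([C@H]2O[C@H]2CO[Si](C)(C)C(C)(C)C)cc1OC
A6 | alternative 3 | [(2S,3R)-5-bromo-2-(4-hydroxy-3,5-dimethoxyphenyl)-7-methoxy-2,3-dihydrobenzofuran-3-yl]methanol (identical with 13) | COc1cc([C@H]2Oc3c(OC)cc(Br)cc3[C@@H]2CO)cc(OC)c1O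
A7 | alternative 3 | (2R)-2-(5-bromo-2-hydroxy-3-methoxyphenyl)-1-(4-hydroxy-3,5-dimethoxyphenyl)propane-1,3-diol (both C1 epimers) | COc1cc(C(O)[C@@H](CO)c2cc(Br)cc(OC)c2O)cc(OC)c1O
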